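The numbers in the tables are simulated for substances that don't exist.

A small charge of catalyst, 0.84 mM against 0.252 M of reagent, has to carry grey, green and violet for 25 h.

in all of them: left-handed substrate 0.084 M; right-handed substrate 0.084 M; reagent 0.252 M

| flask | free catalyst | temperature | remark | time |
|---|---|---|---|---|
| east | 0.42 mM | −10 °C | run made earlier |  |
| south-east | 1.7 mM | 25 °C | run made earlier |  |
| grey | 0.84 mM | −5 °C |  | 25 h |
| green | 0.84 mM | 55 °C |  | 25 h |
| violet | 0.84 mM | 25 °C |  | 25 h |

| run | time / h | left-handed product / % | right-handed product / % |
|---|---|---|---|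
| east | 1.33 | 9.6 | 2.5 |
| east | 2.00 | 11.4 | 0.6 |
| east | 3.00 | 14.8 | 1.9 |
| east | 4.00 | 19.7 | 3.0 |
| east | 6.00 | 26.7 | 4.7 |
| east | 10.0 | 33.4 | 8.8 |
| east | 15.0 | 39.3 | 9.6 |
| south-east | 0.333 | 31.8 | 11.9 |
| south-east | 0.417 | 32.2 | 15.0 |
| south-east | 0.667 | 38.5 | 20.4 |
| south-east | 0.833 | 41.1 | 19.9 |
| south-east | 1.33 | 45.5 | 27.0 |
| south-east | 2.50 | 46.4 | 29.6 |
| south-east | 3.00 | 48.4 | 30.5 |

(each reading ± 1 percentage point)

* which flask leads in excess of left-handed product over right-handed product ("all alike" within 1.5 percentage points) (grey / green / violet / all alike)
* excess of left-handed product over right-handed product at the end, grey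
* excess of left-handed product over right-handed product at the end, green
* excess of left-handed product over right-handed product at the end, violet

- free catalyst is single-handed; left-handed substrate and right-handed substrate are mirror images of each other, charged as a racemate, each of them at the stated concentration
- an excess is below zero if the other one leads

South-east's readings give a ladder of times. By 0.333 h its left-handed substrate is down to 36.4 % of its charge, but the right-handed substrate reaches 46.0 % only at 1.33 h. On the last rung the flask crawls: the products together stand at 72.5 % at 1.33 h and 78.9 % at 3.00 h.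

Dividing the left-handed rate by the right-handed rate cancels catalyst, reagent and clock, provided both substrates pass through the same catalyst and neither feeds the other. What stays is the selectivity factor: the logarithm of the left-handed left-over divided by that of the right-handed left-over. The last east reading gives 7.23, and south-east at 1.33 h gives 3.10. My own straight line of its logarithm against temperature puts grey at a selectivity factor of 6.41.

Violet shares south-east's temperature with half its catalyst, and the readings of that run show an excess of 34.8 % at 61.0 % converted, and 22.7 % at 78.9 %.

The forecast names grey as leader, with 35 % (27 % to 44 %) for grey, 21 % (13 % to 28 %) for green and 33 % (27 % to 39 %) for violet, and it adds: “Grey and violet are nearly tied”.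

    reagent + free catalyst + left-handed substrate → free catalyst + left-handed product (k = 150 L² mol⁻² min⁻¹, Ea = 35.0 kJ mol⁻¹)
    reagent + free catalyst + right-handed substrate → free catalyst + right-handed product (k = 48.0 L² mol⁻² min⁻¹, Ea = 48.0 kJ mol⁻¹)
    left-handed substrate ⇌ right-handed substrate (k = 4.70 × 10⁻⁴ min⁻¹, Ea = 101 kJ mol⁻¹)
    free catalyst → spent catalyst A (k = 0.00270 min⁻¹, Ea = 104 kJ mol⁻¹)
    2 free catalyst → spent catalyst B (k = 4.10 L mol⁻¹ min⁻¹, Ea = 49.0 kJ mol⁻¹)
    (constants at 25 °C)

The flasks give 31.4 % for grey, 26.4 % for green and 22.9 % for violet, so grey leads. At 25.0 h violet has left-overs of 12 % left-handed and 21 % right-handed substrate, whose logarithms divide to 1.38, less than the 3.10 read from south-east. In grey, the factor 6.41 turns the right-handed left-over of 48 % into a left-handed left-over of 0.932 %, where the flask holds 1.8 %, and into an excess of 31.2 %.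

The neighbour like grey but with 0.063 M of reagent keeps 88 % of its right-handed substrate, and the same factor then gives an excess of 64.7 %. The computed flask gives 62.3 %.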